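The C1–C2 bond of the heptan-3-one chain is the basis of the plan: it joins the benzylic carbon on the guaiacyl ring to the carbon alpha to the C3 ketone. The key step exploits the phenolic OH at C4 of that ring, para to the ring carbon carrying C1. A 4-hydroxy-3-methoxybenzyl β-keto ester, formed in the flask from unprotected vanillyl alcohol and a chiral 1,3-dioxin-4-one (a masked acylketene), expels its own carboxylate as a p-quinone methide, and the two recombine at carbon with loss of CO2. One operation forms C1–C2, unveils the C3 ketone and leaves the phenol free. The C5 carbinol comes from an asymmetric vinylogous Mukaiyama aldol; hydrogenolysis finishes.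

Key step: step 7

Assumption: CIP analysis of the target gives (5R) (OH > C4 > C6 > H); the ligand antipode in step 5 is the one that directs attack to the Si face of aldehyde 4, to be confirmed by Mosher analysis of 9.

Step 1
Reactants: 1 3,4-dihydroxy-5-methoxybenzaldehyde (5-hydroxyvanillin)
Product: 2 3,4-bis(benzyloxy)-5-methoxybenzaldehyde
Conditions: BnBr (2.4 equiv), K2CO3, DMF, 60 °C
Reagents that add atoms: benzyl bromide, BrCc1ccccc1
Why: Williamson ether synthesis on both phenoxides; the benzyl ethers should survive every later step and leave in the final hydrogenolysis.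

Step 2
Reactants: 2 3,4-bis(benzyloxy)-5-methoxybenzaldehyde
Product: 3 (E)-3-[3,4-bis(benzyloxy)-5-methoxyphenyl]prop-2-enal
Conditions: Ph3P=CHCHO (1.2 equiv), PhMe, 80 °C
Reagents that add atoms: (triphenylphosphoranylidene)acetaldehyde, O=CC=P(c1ccccc1)(c1ccccc1)c1ccccc1
Why: Wittig reaction of a stabilized ylide, which should give the E-enal as a two-carbon homologation, with the amount of ylide limiting a second homologation.

Step 3
Reactants: 3 (E)-3-[3,4-bis(benzyloxy)-5-methoxyphenyl]prop-2-enal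
Product: 4 3-[3,4-bis(benzyloxy)-5-methoxyphenyl]propanal
Conditions: Hantzsch ester (1.1 equiv), dibenzylammonium trifluoroacetate (5 mol %), THF, rt
Reagents that add atoms: none
Why: Organocatalytic iminium-ion transfer hydrogenation should reduce only the conjugated C=C and leave the aldehyde and the benzyl ethers that H2/Pd would cleave.

Step 4
Reactants: 5 2,2,6-trimethyl-4H-1,3-dioxin-4-one
Product: 7 trimethyl[(2,2-dimethyl-4-methylidene-4H-1,3-dioxin-6-yl)oxy]silane, via lithium dienolate 6 (not isolated)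
Conditions: LDA (commercial solution), THF, −78 °C; TMSCl, −78 °C to rt
Reagents that add atoms: chlorotrimethylsilane, C[Si](C)(C)Cl
Why: Kinetic γ-deprotonation of the vinylogous ester followed by O-silylation of the dienolate (silyl dienol ether formation).

Step 5
Reactants: 4 3-[3,4-bis(benzyloxy)-5-methoxyphenyl]propanal; 7 trimethyl[(2,2-dimethyl-4-methylidene-4H-1,3-dioxin-6-yl)oxy]silane
Product: 9 (R)-6-[4-(3,4-bis(benzyloxy)-5-methoxyphenyl)-2-hydroxybutyl]-2,2-dimethyl-4H-1,3-dioxin-4-one, via silyl ether 8 (not isolated)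
Conditions: Ti(OiPr)4, tridentate Schiff-base ligand from 2-amino-2'-hydroxy-1,1'-binaphthyl and 3-bromo-5-tert-butylsalicylaldehyde, 3,5-di-tert-butylsalicylic acid (3 mol %), Et2O, 0 °C; then TFA, THF/H2O, rt
Reagents that add atoms: none
Why: Catalytic asymmetric vinylogous Mukaiyama aldol in which the dienol ether attacks through its γ-carbon; the chiral Ti(IV) complex fixes the aldehyde face (Si face, giving the R carbinol), and aqueous TFA removes the transferred TMS group.

Step 6
Reactants: 9 (R)-6-[4-(3,4-bis(benzyloxy)-5-methoxyphenyl)-2-hydroxybutyl]-2,2-dimethyl-4H-1,3-dioxin-4-one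
Product: 10 (R)-6-[2-(benzyloxymethoxy)-4-(3,4-bis(benzyloxy)-5-methoxyphenyl)butyl]-2,2-dimethyl-4H-1,3-dioxin-4-one
Conditions: BOMCl, iPr2NEt, Bu4NI (cat.), CH2Cl2, 0 °C to rt
Reagents that add atoms: benzyl chloromethyl ether, ClCOCc1ccccc1
Why: O-alkylation with an α-chloro ether under mild amine base leaves the C–O bond at the stereocenter untouched; the BOM group keeps the carbinol from capturing the acylketene in step 7 and leaves by hydrogenolysis.

Step 7
Reactants: 10 (R)-6-[2-(benzyloxymethoxy)-4-(3,4-bis(benzyloxy)-5-methoxyphenyl)butyl]-2,2-dimethyl-4H-1,3-dioxin-4-one; 11 4-(hydroxymethyl)-2-methoxyphenol (vanillyl alcohol)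
Product: 17 (R)-5-(benzyloxymethoxy)-7-[3,4-bis(benzyloxy)-5-methoxyphenyl]-1-(4-hydroxy-3-methoxyphenyl)heptan-3-one, via acylketene 12 (not isolated), via vanillyl ester 13 (not isolated), via quinone methide 14 (not isolated), via keto acid 15 (not isolated), via benzylated keto acid 16 (not isolated)
Conditions: 11 (1.05 equiv), PhMe, 110 °C (−acetone); then DBU (0.3 equiv), DMSO, 50 °C (−CO2)
Reagents that add atoms: none
Why: Proposed new method: at 110 °C the dioxinone ring of 10 should undergo retro-[4+2] cleavage to acetone and acylketene 12, which the benzylic OH of 11 captures as ester 13; DBU then ionizes the para-OH of the vanillyl group, whose 1,6-elimination expels keto acid 15 (as its carboxylate) and leaves quinone methide 14. The doubly activated C2 of 15, or of the enolate of a second molecule of 13 that afterwards fragments in the same way, adds to the exocyclic CH2 of 14 with rearomatization (1,6-addition), and the benzylated keto acid 16 loses CO2 to give 17. The closest known reaction types are the Carroll rearrangement and the Pd-catalysed decarboxylative benzylation of benzyl β-keto esters, the amine-catalysed decarboxylative 1,6-addition of β-keto acids to p-quinone methides, and the 1,6-elimination of 4-hydroxybenzyl carboxylates. No ring is closed and no stereocenter is created: C2 of 16 is lost again on decarboxylation and the C5–O bond is not involved, so the (R) centre is carried through. The step needs acylation at the benzylic and not the phenolic OH, which is secured because aryl β-keto esters revert to 12 on heating and funnel to 13, and it needs a single C-alkylation at C2, which is secured because C2 alone lies between two carbonyl groups and loses that activation with the CO2.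

Step 8
Reactants: 17 (R)-5-(benzyloxymethoxy)-7-[3,4-bis(benzyloxy)-5-methoxyphenyl]-1-(4-hydroxy-3-methoxyphenyl)heptan-3-one
Product: 18 (R)-7-(3,4-dihydroxy-5-methoxyphenyl)-5-hydroxy-1-(4-hydroxy-3-methoxyphenyl)heptan-3-one
Conditions: H2 (1 atm), Pd(OH)2/C, EtOAc/EtOH, rt
Reagents that add atoms: none
Why: Hydrogenolysis should cleave the two aryl benzyl ethers and the BOM acetal (its hemiacetal collapses to the C5 alcohol) under neutral conditions that neither dehydrate nor retro-aldolize the β-hydroxy ketone.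

Compound list
1 | 3,4-dihydroxy-5-methoxybenzaldehyde (5-hydroxyvanillin) | O=Cc1cc(O)c(O)c(OC)c1 | starting material
2 | 3,4-bis(benzyloxy)-5-methoxybenzaldehyde | O=Cc1cc(OCc2ccccc2)c(OCc2ccccc2)c(OC)c1 | intermediate
3 | (E)-3-[3,4-bis(benzyloxy)-5-methoxyphenyl]prop-2-enal | O=C/C=C/c1cc(OCc2ccccc2)c(OCc2ccccc2)c(OC)c1 | intermediate
4 | 3-[3,4-bis(benzyloxy)-5-methoxyphenyl]propanal | O=CCCc1cc(OCc2ccccc2)c(OCc2ccccc2)c(OC)c1 | intermediate
5 | 2,2,6-trimethyl-4H-1,3-dioxin-4-one | CC1=CC(=O)OC(C)(C)O1 | starting material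
6 | lithium 2,2-dimethyl-4-methylidene-4H-1,3-dioxin-6-olate (lithium dienolate of 5, not isolated) | [Li+].[O-]C1=CC(=C)OC(C)(C)O1 | intermediate
7 | trimethyl[(2,2-dimethyl-4-methylidene-4H-1,3-dioxin-6-yl)oxy]silane | C=C1C=C(O[Si](C)(C)C)OC(C)(C)O1 | intermediate
8 | (R)-6-[4-(3,4-bis(benzyloxy)-5-methoxyphenyl)-2-(trimethylsilyloxy)butyl]-2,2-dimethyl-4H-1,3-dioxin-4-one (not isolated) | CC1(C)OC(C[C@H](O[Si](C)(C)C)CCc2cc(OCc3ccccc3)c(OCc3ccccc3)c(OC)c2)=CC(=O)O1 | intermediate
9 | (R)-6-[4-(3,4-bis(benzyloxy)-5-methoxyphenyl)-2-hydroxybutyl]-2,2-dimethyl-4H-1,3-dioxin-4-one | CC1(C)OC(C[C@H](O)CCc2cc(OCc3ccccc3)c(OCc3ccccc3)c(OC)c2)=CC(=O)O1 | intermediate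
10 | (R)-6-[2-(benzyloxymethoxy)-4-(3,4-bis(benzyloxy)-5-methoxyphenyl)butyl]-2,2-dimethyl-4H-1,3-dioxin-4-one | CC1(C)OC(C[C@H](OCOCc2ccccc2)CCc2cc(OCc3ccccc3)c(OCc3ccccc3)c(OC)c2)=CC(=O)O1 | intermediate
11 | 4-(hydroxymethyl)-2-methoxyphenol (vanillyl alcohol) | COc1cc(CO)ccc1O | starting material
12 | (R)-5-(benzyloxymethoxy)-7-[3,4-bis(benzyloxy)-5-methoxyphenyl]hept-1-ene-1,3-dione (acylketene, not isolated) | O=C=CC(=O)C[C@H](OCOCc1ccccc1)CCc1cc(OCc2ccccc2)c(OCc2ccccc2)c(OC)c1 | intermediate
13 | 4-hydroxy-3-methoxybenzyl (R)-5-(benzyloxymethoxy)-7-[3,4-bis(benzyloxy)-5-methoxyphenyl]-3-oxoheptanoate (not isolated) | COc1cc(COC(=O)CC(=O)C[C@H](OCOCc2ccccc2)CCc2cc(OCc3ccccc3)c(OCc3ccccc3)c(OC)c2)ccc1O | intermediate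
14 | 2-methoxy-4-methylidenecyclohexa-2,5-dien-1-one (p-quinone methide, not isolated) | C=C1C=CC(=O)C(OC)=C1 | intermediate
15 | (R)-5-(benzyloxymethoxy)-7-[3,4-bis(benzyloxy)-5-methoxyphenyl]-3-oxoheptanoic acid (present as its DBU-H+ carboxylate, not isolated) | OC(=O)CC(=O)C[C@H](OCOCc1ccccc1)CCc1cc(OCc2ccccc2)c(OCc2ccccc2)c(OC)c1 | intermediate
16 | (5R)-5-(benzyloxymethoxy)-7-[3,4-bis(benzyloxy)-5-methoxyphenyl]-2-(4-hydroxy-3-methoxybenzyl)-3-oxoheptanoic acid (C2 epimers, not isolated) | COc1cc(CC(C(=O)O)C(=O)C[C@H](OCOCc2ccccc2)CCc2cc(OCc3ccccc3)c(OCc3ccccc3)c(OC)c2)ccc1O | intermediate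
17 | (R)-5-(benzyloxymethoxy)-7-[3,4-bis(benzyloxy)-5-methoxyphenyl]-1-(4-hydroxy-3-methoxyphenyl)heptan-3-one | COc1cc(CCC(=O)C[C@H](OCOCc2ccccc2)CCc2cc(OCc3ccccc3)c(OCc3ccccc3)c(OC)c2)ccc1O | intermediate
18 | (R)-7-(3,4-dihydroxy-5-methoxyphenyl)-5-hydroxy-1-(4-hydroxy-3-methoxyphenyl)heptan-3-one | COc1cc(CCC(=O)C[C@H](O)CCc2cc(O)c(O)c(OC)c2)ccc1O | target

Total step count: 8. Longest linear sequence: 7 steps (1, 2, 3, 5, 6, 7, 8, from 5-hydroxyvanillin); step 4 is a one-step side branch.

Steps most likely to fail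

Step 7. The quinone methide may be released too slowly from the small phenoxide fraction in an aprotic medium. The liberated β-keto acid may also lose CO2 before it is benzylated, which leaves the quinone methide to oligomerize. The fallback uses known chemistry and sets out from 10. Thermolysis of 10 with benzyl alcohol (PhMe, 110 °C) should give benzyl (R)-5-(benzyloxymethoxy)-7-[3,4-bis(benzyloxy)-5-methoxyphenyl]-3-oxoheptanoate F1 by acylketene capture. Its enolate (K2CO3, acetone, rt) is alkylated with 1-(benzyloxy)-4-(bromomethyl)-2-methoxybenzene F2, which is made from commercial 4-(benzyloxy)-3-methoxybenzyl alcohol with PBr3 (Et2O, 0 °C). This should give benzyl (5R)-2-[4-(benzyloxy)-3-methoxybenzyl]-5-(benzyloxymethoxy)-7-[3,4-bis(benzyloxy)-5-methoxyphenyl]-3-oxoheptanoate F3. Hydrogenolysis (H2, Pd(OH)2/C, EtOAc/EtOH, rt to 40 °C) removes the benzyl ester, the three aryl benzyl ethers and the BOM group. The resulting (5R)-7-(3,4-dihydroxy-5-methoxyphenyl)-5-hydroxy-2-(4-hydroxy-3-methoxybenzyl)-3-oxoheptanoic acid F4 should decarboxylate in the flask. The fallback comes back to the route at 18 and replaces steps 7 and 8.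

Step 5. Facial discrimination may be insufficient with an unbranched aliphatic aldehyde, so that the carbinol is formed with low enantiomeric purity. The fallback sets the centre by reduction instead of by C–C bond formation and sets out from 4 and 7. A BF3·OEt2-mediated vinylogous Mukaiyama aldol (CH2Cl2, −78 °C) should give racemic 6-[4-(3,4-bis(benzyloxy)-5-methoxyphenyl)-2-hydroxybutyl]-2,2-dimethyl-4H-1,3-dioxin-4-one F5. Dess–Martin oxidation (CH2Cl2, rt) gives 6-[4-(3,4-bis(benzyloxy)-5-methoxyphenyl)-2-oxobutyl]-2,2-dimethyl-4H-1,3-dioxin-4-one F6. An (R)-selective ketoreductase chosen from a screening panel (NADP+, iPrOH recycling, pH 7 buffer/DMSO, 30 °C) reduces F6, and the fallback comes back to the route at 9.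

Step 2. The product enal may be homologated a second time to the dienal, and the electron-rich aldehyde may convert slowly. The fallback sets out from 2. Horner–Wadsworth–Emmons olefination with triethyl phosphonoacetate (NaH, THF, 0 °C to rt) should give ethyl (E)-3-[3,4-bis(benzyloxy)-5-methoxyphenyl]prop-2-enoate F7. Conjugate reduction (NaBH4, NiCl2·6H2O, MeOH, 0 °C) gives ethyl 3-[3,4-bis(benzyloxy)-5-methoxyphenyl]propanoate F8. DIBAL-H (PhMe, −78 °C) then reduces the ester to the aldehyde, and the fallback comes back to the route at 4, which also bypasses step 3.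

Further compounds
F1 | step 7 | benzyl (R)-5-(benzyloxymethoxy)-7-[3,4-bis(benzyloxy)-5-methoxyphenyl]-3-oxoheptanoate | O=C(CC(=O)C[C@H](OCOCc1ccccc1)CCc1cc(OCc2ccccc2)c(OCc2ccccc2)c(OC)c1)OCc1ccccc1
F2 | step 7 | 1-(benzyloxy)-4-(bromomethyl)-2-methoxybenzene | COc1cc(CBr)ccc1OCc1ccccc1
F3 | step 7 | benzyl (5R)-2-[4-(benzyloxy)-3-methoxybenzyl]-5-(benzyloxymethoxy)-7-[3,4-bis(benzyloxy)-5-methoxyphenyl]-3-oxoheptanoate (C2 epimers) | COc1cc(CC(C(=O)OCc2ccccc2)C(=O)C[C@H](OCOCc2ccccc2)CCc2cc(OCc3ccccc3)c(OCc3ccccc3)c(OC)c2)ccc1OCc1ccccc1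
F4 | step 7 | (5R)-7-(3,4-dihydroxy-5-methoxyphenyl)-5-hydroxy-2-(4-hydroxy-3-methoxybenzyl)-3-oxoheptanoic acid (C2 epimers) | COc1cc(CC(C(=O)O)C(=O)C[C@H](O)CCc2cc(O)c(O)c(OC)c2)ccc1O
F5 | step 5 | racemic 6-[4-(3,4-bis(benzyloxy)-5-methoxyphenyl)-2-hydroxybutyl]-2,2-dimethyl-4H-1,3-dioxin-4-one | CC1(C)OC(CC(O)CCc2cc(OCc3ccccc3)c(OCc3ccccc3)c(OC)c2)=CC(=O)O1
F6 | step 5 | 6-[4-(3,4-bis(benzyloxy)-5-methoxyphenyl)-2-oxobutyl]-2,2-dimethyl-4H-1,3-dioxin-4-one | CC1(C)OC(CC(=O)CCc2cc(OCc3ccccc3)c(OCc3ccccc3)c(OC)c2)=CC(=O)O1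
F7 | step 2 | ethyl (E)-3-[3,4-bis(benzyloxy)-5-methoxyphenyl]prop-2-enoate | CCOC(=O)/C=C/c1cc(OCc2ccccc2)c(OCc2ccccc2)c(OC)c1
F8 | step 2 | ethyl 3-[3,4-bis(benzyloxy)-5-methoxyphenyl]propanoate | CCOC(=O)CCc1cc(OCc2ccccc2)c(OCc2ccccc2)c(OC)c1
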